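**Retrosynthetic overview**

- Ester ends: the C7 methacrylate comes from acylation; the C9 isobutyrate and the C7 carbinol come together from a C9-hydroxy C7-ketone by Evans–Tishchenko reduction; the C9 hydroxyl comes from asymmetric conjugate borylation of a cycloheptenone.
- Seven-membered ring (formed last): intramolecular aldol condensation of a C7 methyl ketone with a C9 aldehyde, both held on the same face of the cyclobutane.
- Cyclobutane and six-membered ring (formed together, first): intramolecular vinylketene–alkene [2+2] of an acyclic silyloxy trienoic acid; the silyloxy stereocentre (later the C1 ketone) fixes C4, C10 and C11.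
- Key C–C bond (future C1–C2): intermolecular catalytic asymmetric vinylogous Mukaiyama aldol of (2E)-3-methylpenta-2,4-dienal with the silyl dienolate of methyl 3-methylbut-2-enoate.

Assumption (numbering): tricyclic compounds use longipinane numbering (C1 ketone, C2=C3 with C3–Me, cyclobutane C4–C5–C11–C10, C6 gem-dimethyl, C7/C9 oxygenated, C10–Me); bicyclic intermediates keep a fixed bicyclo[3.1.1]heptane numbering in which C2, C4, C6 and C7 become longipinane C1, C3, C5 and C10.
Assumption (catalyst sense): the (S,S)-bisphosphoramide in step 4 and the (R)-ligand in step 16 are taken to give the 5S and 9R products; if Mosher analysis shows the opposite sense, the enantiomeric catalyst or ligand is used.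

**Step 1**
Reactants: 1 (2E)-3-methylpent-2-en-4-yn-1-ol
Product: 2 (2E)-3-methylpenta-2,4-dien-1-ol
Conditions: H2 (1 atm), Pd/CaCO3/Pb(OAc)2 (Lindlar catalyst), quinoline, EtOAc, 0 °C to rt
Reagents that add atoms: none
Why: Lindlar semi-hydrogenation stops at the alkene because the poisoned palladium surface binds the terminal alkyne much more strongly than the diene, and the E trisubstituted alkene is untouched.

**Step 2**
Reactants: 2 (2E)-3-methylpenta-2,4-dien-1-ol
Product: 3 (2E)-3-methylpenta-2,4-dienal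
Conditions: MnO2 (activated, excess), CH2Cl2, rt; filtered and used as a cold solution
Reagents that add atoms: none
Why: MnO2 allylic oxidation is selective for allylic alcohols under neutral conditions and does not scramble the E geometry.

**Step 3**
Reactants: 4 methyl 3-methylbut-2-enoate
Product: 5 tert-butyl[(1-methoxy-3-methylbuta-1,3-dien-1-yl)oxy]dimethylsilane
Conditions: LiN(i-Pr)2, THF/DMPU, −78 °C; then TBSCl, −78 °C to rt
Reagents that add atoms: tert-butyldimethylsilyl chloride CC(C)(C)[Si](C)(C)Cl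
Why: Kinetic γ-deprotonation of the senecioate and O-silylation of the extended enolate give the silyl dienol ether (silyl ketene acetal formation) needed as the vinylogous nucleophile.

**Step 4**
Reactants: 3 (2E)-3-methylpenta-2,4-dienal; 5 silyl dienolate
Product: 6 methyl (2E,5S,6E)-5-hydroxy-3,7-dimethylnona-2,6,8-trienoate
Conditions: SiCl4 (1.1 equiv), (S,S)-Denmark bisphosphoramide (5 mol %), i-Pr2NEt (10 mol %), CH2Cl2, −78 °C; aq. NaHCO3 work-up
Reagents that add atoms: none
Why: This catalytic asymmetric vinylogous Mukaiyama aldol joins the two fragments with 1,2- and γ-selectivity to give the E-enoate, and the chiral phosphoramide-bound silicon Lewis acid directs Si-face attack on the aldehyde to set C5 as S.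

**Step 5**
Reactants: 6 hydroxy trienoate
Product: 7 methyl (2E,5S,6E)-5-{[tert-butyl(dimethyl)silyl]oxy}-3,7-dimethylnona-2,6,8-trienoate
Conditions: TBSCl, imidazole, DMF, 0 °C to rt
Reagents that add atoms: tert-butyldimethylsilyl chloride CC(C)(C)[Si](C)(C)Cl
Why: Standard silylation protects the acid-sensitive dienylic alcohol without touching the stereocentre and installs the bulky group that later controls the cycloaddition face.

**Step 6**
Reactants: 7 silyloxy trienoate
Product: 8 (2E,5S,6E)-5-{[tert-butyl(dimethyl)silyl]oxy}-3,7-dimethylnona-2,6,8-trienoic acid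
Conditions: LiOH, THF/MeOH/H2O, rt to 40 °C; then dilute HCl to pH 4 at 0 °C
Reagents that add atoms: lithium hydroxide [Li+].[OH-]
Why: Saponification of the methyl ester leaves the TBS ether and both alkene geometries intact, since the E-enoate cannot lactonise or eliminate.

**Step 7**
Reactants: 8 silyloxy trienoic acid
Product: 11 (1R,2S,5R,7R)-2-{[tert-butyl(dimethyl)silyl]oxy}-7-ethenyl-7-methyl-4-methylidenebicyclo[3.1.1]heptan-6-one, via acyl chloride 9 (not isolated), via vinylketene 10 (not isolated)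
Conditions: 1-chloro-N,N,2-trimethylprop-1-en-1-amine, CH2Cl2, 0 °C to rt; then slow addition to Et3N (5 equiv) in toluene (0.01 M), reflux
Reagents that add atoms: none
Why: Dehydrochlorination at the methyl group cis to the carbonyl gives the vinylketene, which undergoes the crossed intramolecular ketene–alkene [2+2] cycloaddition (carbonyl carbon to the less substituted alkene carbon); the E alkene puts the C7 methyl syn to the three-carbon bridge, and 1,3-allylic strain between the silyloxy carbon and that methyl sends the ketene to the face opposite the OTBS group, setting C1, C5 and C7.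

**Step 8**
Reactants: 11 bicyclic cyclobutanone
Product: 12 2-[(1R,2S,5S,7R)-2-{[tert-butyl(dimethyl)silyl]oxy}-7-ethenyl-7-methyl-4-methylidenebicyclo[3.1.1]heptan-6-ylidene]acetonitrile (E/Z mixture)
Conditions: (EtO)2P(O)CH2CN, NaH, THF, 0 °C to rt
Reagents that add atoms: diethyl cyanomethylphosphonate N#CCP(=O)(OCC)OCC
Why: Horner–Wadsworth–Emmons olefination works well on the strained, non-enolisable cyclobutanone with this small stabilised phosphonate anion, and the alkene geometry is irrelevant.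

**Step 9**
Reactants: 12 alkylidene nitrile
Product: 13 2-[(1R,2S,5R,6S,7R)-2-{[tert-butyl(dimethyl)silyl]oxy}-7-ethenyl-7-methyl-4-methylidenebicyclo[3.1.1]heptan-6-yl]acetonitrile
Conditions: Cu(OAc)2 (5 mol %), Xantphos (5 mol %), (EtO)2MeSiH, t-BuOH, toluene, 0 °C to rt
Reagents that add atoms: none
Why: Copper hydride conjugate reduction touches only the activated alkene and delivers hydride to C6 from the face syn to the three-carbon bridge, because the other face is blocked by the pseudo-axial C7 vinyl group, so the cyanomethyl arm ends up cis to the vinyl group as the later ring closure requires.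

**Step 10**
Reactants: 13 cyanomethyl compound
Product: 15 2-[(1R,2S,5R,6S,7R)-2-{[tert-butyl(dimethyl)silyl]oxy}-7-ethenyl-7-methyl-4-methylidenebicyclo[3.1.1]heptan-6-yl]-2-methylpropanenitrile, via monomethyl nitrile 14 (not isolated)
Conditions: LiN(i-Pr)2, THF, −78 °C, then MeI, −78 to 0 °C; second charge LiN(i-Pr)2 (THF/DMPU), then MeI, −78 °C to rt
Reagents that add atoms: iodomethane CI
Why: Two successive nitrile-anion alkylations with the small, linear nitrile anion and methyl iodide build the quaternary gem-dimethyl carbon reliably.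

**Step 11**
Reactants: 15 tertiary nitrile
Product: 17 3-[(1R,2S,5R,6S,7R)-2-{[tert-butyl(dimethyl)silyl]oxy}-7-ethenyl-7-methyl-4-methylidenebicyclo[3.1.1]heptan-6-yl]-3-methylbutan-2-one, via ketimine 16 (not isolated)
Conditions: MeLi (3 equiv), Et2O, 0 °C to rt; then aq. AcOH/THF, rt
Reagents that add atoms: methyllithium [Li]C; water O
Why: Organolithium addition to a nitrile stops at the N-lithio imine, and mild acidic hydrolysis of the ketimine gives the methyl ketone without harming the TBS ether or the exocyclic alkene.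

**Step 12**
Reactants: 17 silyloxy methyl ketone
Product: 18 3-[(1R,2S,5R,6S,7R)-7-ethenyl-2-hydroxy-7-methyl-4-methylidenebicyclo[3.1.1]heptan-6-yl]-3-methylbutan-2-one
Conditions: HF·pyridine, pyridine, THF, 0 °C to rt
Reagents that add atoms: none
Why: Buffered fluoride desilylation frees the secondary alcohol under conditions too weakly acidic to open the pinane-type cyclobutane.

**Step 13**
Reactants: 18 hydroxy ketone
Product: 20 (1R,5R,6S,7R)-7-ethenyl-4,7-dimethyl-6-(2-methyl-3-oxobutan-2-yl)bicyclo[3.1.1]hept-3-en-2-one, via exo-methylene ketone 19 (not isolated)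
Conditions: Dess–Martin periodinane, CH2Cl2, rt; aq. NaHCO3 wash; then DBU (0.2 equiv), CH2Cl2, rt
Reagents that add atoms: none
Why: Dess–Martin oxidation gives the β,γ-unsaturated ketone, and base-mediated alkene isomerisation through the doubly activated methylene moves the double bond into conjugation to give the verbenone-type enone, with the bridgehead α-carbon unable to enolise.

**Step 14**
Reactants: 20 vinyl enone
Product: 22 (1R,5R,6S,7R)-4,7-dimethyl-6-(2-methyl-3-oxobutan-2-yl)-2-oxobicyclo[3.1.1]hept-3-ene-7-carbaldehyde, via vicinal diol 21 (not isolated)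
Conditions: OsO4 (2 mol %), NaIO4 (4 equiv), 2,6-lutidine, dioxane/H2O 3:1, rt
Reagents that add atoms: osmium tetroxide O=[Os](=O)(=O)=O; sodium periodate [Na+].[O-]I(=O)(=O)=O
Why: Lemieux–Johnson oxidative cleavage is chemoselective for the electron-rich monosubstituted vinyl group over the hindered, electron-poor trisubstituted enone.

**Step 15**
Reactants: 22 keto aldehyde
Product: 24 (4R,5S,10R,11R)-longipina-2,8-diene-1,7-dione, via aldol 23 (not isolated)
Conditions: NaOMe (0.3 equiv), MeOH, 0 to 45 °C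
Reagents that add atoms: none
Why: This intramolecular aldol condensation has a single enolisable position (the methyl ketone) and a single non-enolisable aldehyde held close on the same cyclobutane face, and E1cB dehydration drives closure of the seven-membered ring as the cis-enone.

**Step 16**
Reactants: 24 tricyclic dienedione
Product: 26 (4R,5S,9R,10R,11R)-9-hydroxylongipin-2-ene-1,7-dione, via boronate 25 (not isolated)
Conditions: CuCl (5 mol %), NaOt-Bu (8 mol %), (R)-DTBM-SEGPHOS (6 mol %), B2pin2 (1.2 equiv), MeOH (2 equiv), THF, 0 °C to rt; then H2O2, pH 7 phosphate buffer, 0 °C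
Reagents that add atoms: hydrogen peroxide OO
Why: Copper-catalysed enantioselective conjugate borylation adds only to the β-monosubstituted cycloheptenone (the β,β-disubstituted enone is inert), the ligand sets C9 as R because the two enone faces are nearly equivalent in the substrate, and the buffered oxidation of the C–B bond retains configuration.

**Step 17**
Reactants: 26 β-hydroxy ketone
Product: 27 (4R,5S,7R,9R,10R,11R)-7-hydroxy-1-oxolongipin-2-en-9-yl 2-methylpropanoate
Conditions: i-PrCHO (8 equiv), SmI2 (0.3 equiv), THF, −10 °C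
Reagents that add atoms: 2-methylpropanal CC(C)C=O
Why: In the Evans–Tishchenko reduction the samarium-bound hemiacetal on O9 delivers hydride intramolecularly to the C7 ketone on the face of the C9 oxygen, which sets C7 as R (trans to O9), leaves the isobutyrate on O9, and leaves the enone alone.

**Step 18**
Reactants: 27 hydroxy isobutyrate
Product: 28 (4R,5S,7R,9R,10R,11R)-9-(2-methylpropanoyloxy)-1-oxolongipin-2-en-7-yl 2-methylprop-2-enoate
Conditions: methacrylic anhydride, DMAP, Et3N, BHT (trace), CH2Cl2, rt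
Reagents that add atoms: methacrylic anhydride C=C(C)C(=O)OC(=O)C(C)=C
Why: DMAP-catalysed acylation esterifies the remaining hindered secondary alcohol without touching any stereocentre, and the trans-1,3 arrangement disfavours isobutyrate migration.

**Compound list**

1 | (2E)-3-methylpent-2-en-4-yn-1-ol | OC/C=C(\C)C#C | starting material
2 | (2E)-3-methylpenta-2,4-dien-1-ol | OC/C=C(\C)C=C | intermediate
3 | (2E)-3-methylpenta-2,4-dienal | O=C/C=C(\C)C=C | intermediate
4 | methyl 3-methylbut-2-enoate | COC(=O)C=C(C)C | starting material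
5 | tert-butyl[(1-methoxy-3-methylbuta-1,3-dien-1-yl)oxy]dimethylsilane (ketene acetal geometry not controlled) | C=C(C)C=C(OC)O[Si](C)(C)C(C)(C)C | intermediate
6 | methyl (2E,5S,6E)-5-hydroxy-3,7-dimethylnona-2,6,8-trienoate | COC(=O)/C=C(\C)C[C@H](O)/C=C(\C)C=C | intermediate
7 | methyl (2E,5S,6E)-5-{[tert-butyl(dimethyl)silyl]oxy}-3,7-dimethylnona-2,6,8-trienoate | COC(=O)/C=C(\C)C[C@H](O[Si](C)(C)C(C)(C)C)/C=C(\C)C=C | intermediate
8 | (2E,5S,6E)-5-{[tert-butyl(dimethyl)silyl]oxy}-3,7-dimethylnona-2,6,8-trienoic acid | OC(=O)/C=C(\C)C[C@H](O[Si](C)(C)C(C)(C)C)/C=C(\C)C=C | intermediate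
9 | (2E,5S,6E)-5-{[tert-butyl(dimethyl)silyl]oxy}-3,7-dimethylnona-2,6,8-trienoyl chloride | ClC(=O)/C=C(\C)C[C@H](O[Si](C)(C)C(C)(C)C)/C=C(\C)C=C | intermediate
10 | (5S,6E)-5-{[tert-butyl(dimethyl)silyl]oxy}-7-methyl-3-methylidenenona-1,6,8-trien-1-one (vinylketene) | O=C=CC(=C)C[C@H](O[Si](C)(C)C(C)(C)C)/C=C(\C)C=C | intermediate
11 | (1R,2S,5R,7R)-2-{[tert-butyl(dimethyl)silyl]oxy}-7-ethenyl-7-methyl-4-methylidenebicyclo[3.1.1]heptan-6-one | C=C[C@@]1(C)[C@@H]2[C@@H](O[Si](C)(C)C(C)(C)C)CC(=C)[C@H]1C2=O | intermediate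
12 | 2-[(1R,2S,5S,7R)-2-{[tert-butyl(dimethyl)silyl]oxy}-7-ethenyl-7-methyl-4-methylidenebicyclo[3.1.1]heptan-6-ylidene]acetonitrile (E/Z mixture) | C=C[C@@]1(C)[C@@H]2[C@@H](O[Si](C)(C)C(C)(C)C)CC(=C)[C@H]1C2=CC#N | intermediate
13 | 2-[(1R,2S,5R,6S,7R)-2-{[tert-butyl(dimethyl)silyl]oxy}-7-ethenyl-7-methyl-4-methylidenebicyclo[3.1.1]heptan-6-yl]acetonitrile | C=C[C@@]1(C)[C@@H]2[C@@H](O[Si](C)(C)C(C)(C)C)CC(=C)[C@H]1[C@@H]2CC#N | intermediate
14 | α-monomethyl homologue of 13, 2-(bicycloheptan-6-yl)propanenitrile (epimers at the nitrile α-carbon) | C=C[C@@]1(C)[C@@H]2[C@@H](O[Si](C)(C)C(C)(C)C)CC(=C)[C@H]1[C@@H]2C(C)C#N | intermediate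
15 | 2-[(1R,2S,5R,6S,7R)-2-{[tert-butyl(dimethyl)silyl]oxy}-7-ethenyl-7-methyl-4-methylidenebicyclo[3.1.1]heptan-6-yl]-2-methylpropanenitrile | C=C[C@@]1(C)[C@@H]2[C@@H](O[Si](C)(C)C(C)(C)C)CC(=C)[C@H]1[C@@H]2C(C)(C)C#N | intermediate
16 | 3-[(1R,2S,5R,6S,7R)-2-{[tert-butyl(dimethyl)silyl]oxy}-7-ethenyl-7-methyl-4-methylidenebicyclo[3.1.1]heptan-6-yl]-3-methylbutan-2-imine | C=C[C@@]1(C)[C@@H]2[C@@H](O[Si](C)(C)C(C)(C)C)CC(=C)[C@H]1[C@@H]2C(C)(C)C(C)=N | intermediate
17 | 3-[(1R,2S,5R,6S,7R)-2-{[tert-butyl(dimethyl)silyl]oxy}-7-ethenyl-7-methyl-4-methylidenebicyclo[3.1.1]heptan-6-yl]-3-methylbutan-2-one | C=C[C@@]1(C)[C@@H]2[C@@H](O[Si](C)(C)C(C)(C)C)CC(=C)[C@H]1[C@@H]2C(C)(C)C(C)=O | intermediate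
18 | 3-[(1R,2S,5R,6S,7R)-7-ethenyl-2-hydroxy-7-methyl-4-methylidenebicyclo[3.1.1]heptan-6-yl]-3-methylbutan-2-one | C=C[C@@]1(C)[C@@H]2[C@@H](O)CC(=C)[C@H]1[C@@H]2C(C)(C)C(C)=O | intermediate
19 | (1R,5R,6S,7R)-7-ethenyl-7-methyl-4-methylidene-6-(2-methyl-3-oxobutan-2-yl)bicyclo[3.1.1]heptan-2-one | C=C[C@@]1(C)[C@@H]2C(=O)CC(=C)[C@H]1[C@@H]2C(C)(C)C(C)=O | intermediate
20 | (1R,5R,6S,7R)-7-ethenyl-4,7-dimethyl-6-(2-methyl-3-oxobutan-2-yl)bicyclo[3.1.1]hept-3-en-2-one | C=C[C@@]1(C)[C@@H]2C(=O)C=C(C)[C@H]1[C@@H]2C(C)(C)C(C)=O | intermediate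
21 | (1R,5R,6S,7R)-7-(1,2-dihydroxyethyl)-4,7-dimethyl-6-(2-methyl-3-oxobutan-2-yl)bicyclo[3.1.1]hept-3-en-2-one (carbinol epimers) | OCC(O)[C@@]1(C)[C@@H]2C(=O)C=C(C)[C@H]1[C@@H]2C(C)(C)C(C)=O | intermediate
22 | (1R,5R,6S,7R)-4,7-dimethyl-6-(2-methyl-3-oxobutan-2-yl)-2-oxobicyclo[3.1.1]hept-3-ene-7-carbaldehyde | O=C[C@@]1(C)[C@@H]2C(=O)C=C(C)[C@H]1[C@@H]2C(C)(C)C(C)=O | intermediate
23 | (4R,5S,10R,11R)-9-hydroxylongipin-2-ene-1,7-dione (C9 epimers) | O=C1CC(O)[C@@]2(C)[C@@H]3C(=O)C=C(C)[C@H]2[C@@H]3C1(C)C | intermediate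
24 | (4R,5S,10R,11R)-longipina-2,8-diene-1,7-dione | O=C1C=C[C@@]2(C)[C@@H]3C(=O)C=C(C)[C@H]2[C@@H]3C1(C)C | intermediate
25 | (4R,5S,9R,10R,11R)-9-(4,4,5,5-tetramethyl-1,3,2-dioxaborolan-2-yl)longipin-2-ene-1,7-dione | O=C1C[C@@H](B4OC(C)(C)C(C)(C)O4)[C@@]2(C)[C@@H]3C(=O)C=C(C)[C@H]2[C@@H]3C1(C)C | intermediate
26 | (4R,5S,9R,10R,11R)-9-hydroxylongipin-2-ene-1,7-dione | O=C1C[C@@H](O)[C@@]2(C)[C@@H]3C(=O)C=C(C)[C@H]2[C@@H]3C1(C)C | intermediate
27 | (4R,5S,7R,9R,10R,11R)-7-hydroxy-1-oxolongipin-2-en-9-yl 2-methylpropanoate | O[C@@H]1C[C@@H](OC(=O)C(C)C)[C@@]2(C)[C@@H]3C(=O)C=C(C)[C@H]2[C@@H]3C1(C)C | intermediate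
28 | (4R,5S,7R,9R,10R,11R)-9-(2-methylpropanoyloxy)-1-oxolongipin-2-en-7-yl 2-methylprop-2-enoate (CNP0214356.1) | C=C(C)C(=O)O[C@@H]1C[C@@H](OC(=O)C(C)C)[C@@]2(C)[C@@H]3C(=O)C=C(C)[C@H]2[C@@H]3C1(C)C | target

**Totals and risks**

Total step count: 18. Longest linear sequence: 17 steps (1 to 28 through steps 1, 2 and 4–18).

Most likely to fail, step 7 (ketene cycloaddition on a functionalised diene; yield and facial control). The fallback sets out from 8 and comes back at 11. Acid 8 is converted with the same chloroenamine and then dimethylamine into (2E,5S,6E)-5-{[tert-butyl(dimethyl)silyl]oxy}-N,N,3,7-tetramethylnona-2,6,8-trienamide F1. Tf2O and 2,4,6-collidine in 1,2-dichloroethane at 80 °C turn F1 into a vinylketeniminium ion, which is more electrophilic than the ketene and cannot dimerise. It undergoes the same intramolecular [2+2] under the same 1,3-allylic strain control to give the cyclobutaniminium salt N-[(1S,2S,5R,7R)-2-{[tert-butyl(dimethyl)silyl]oxy}-7-ethenyl-7-methyl-4-methylidenebicyclo[3.1.1]heptan-6-ylidene]-N-methylmethanaminium trifluoromethanesulfonate F2, and aqueous NaHCO3 hydrolysis returns ketone 11.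

Most likely to fail, step 15 (aldol closure of the strained seven-membered enone). The fallback sets out from 20 and comes back at 24, bypassing 22. The methyl ketone of 20 is α-methylenated (paraformaldehyde, N-methylanilinium trifluoroacetate, THF, reflux) to the vinyl ketone (1R,5R,6S,7R)-7-ethenyl-4,7-dimethyl-6-(2-methyl-3-oxopent-4-en-2-yl)bicyclo[3.1.1]hept-3-en-2-one F3. Ring-closing metathesis between its two monosubstituted alkenes with the second-generation Hoveyda–Grubbs catalyst (toluene, 80 °C) closes the cycloheptenone irreversibly and gives 24.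

Most likely to fail, step 16 (enantioselective borylation at a β-carbon next to a quaternary centre). The fallback sets out from 22 and comes back at 26. The aldol of step 15 is stopped before dehydration (NaOMe cat., MeOH, −20 °C, short time) and the two C9 epimers of 23 are separated by chromatography. The 9R epimer is 26. The epimer (4R,5S,9S,10R,11R)-9-hydroxylongipin-2-ene-1,7-dione F4 is returned to the same basic conditions, where retro-aldol and re-aldol regenerate the mixture for another separation.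

**Further compounds**

F1 | step 7 | (2E,5S,6E)-5-{[tert-butyl(dimethyl)silyl]oxy}-N,N,3,7-tetramethylnona-2,6,8-trienamide | CN(C)C(=O)/C=C(\C)C[C@H](O[Si](C)(C)C(C)(C)C)/C=C(\C)C=C
F2 | step 7 | N-[(1S,2S,5R,7R)-2-{[tert-butyl(dimethyl)silyl]oxy}-7-ethenyl-7-methyl-4-methylidenebicyclo[3.1.1]heptan-6-ylidene]-N-methylmethanaminium trifluoromethanesulfonate | C=C[C@@]1(C)[C@@H]2[C@@H](O[Si](C)(C)C(C)(C)C)CC(=C)[C@H]1C2=[N+](C)C.[O-]S(=O)(=O)C(F)(F)F
F3 | step 15 | (1R,5R,6S,7R)-7-ethenyl-4,7-dimethyl-6-(2-methyl-3-oxopent-4-en-2-yl)bicyclo[3.1.1]hept-3-en-2-one | C=C[C@@]1(C)[C@@H]2C(=O)C=C(C)[C@H]1[C@@H]2C(C)(C)C(=O)C=C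
F4 | step 16 | (4R,5S,9S,10R,11R)-9-hydroxylongipin-2-ene-1,7-dione | O=C1C[C@H](O)[C@@]2(C)[C@@H]3C(=O)C=C(C)[C@H]2[C@@H]3C1(C)C
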